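At 12 h the flask is read, and how the reagent was shared out by then is reckoned by counting the half-lives of one species against those of another.

    reagent + double product → tris adduct (k1 = 0.010 L mol⁻¹ min⁻¹)
    reagent + single product → double product (k2 = 0.013 L mol⁻¹ min⁻¹)
    substrate + double product → side product (k3 = 5.6 × 10⁻⁴ L mol⁻¹ min⁻¹)
    substrate + reagent → single product (k4 = 0.0028 L mol⁻¹ min⁻¹)

substrate 2.0 M; reagent 1.90 M; time 12 h

1. which holds at 12 h: what has brought the reaction to rest, or that it has not come to rest (it is still moving / all of the substrate has reacted)
2. how much tris adduct there is at 12 h, in percent of the substrate charged
3. how much single product there is at 12 h, in percent of the substrate charged

- a species is counted by the substrate in it: one side product counts as two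
- the reaction counts as stopped when no species that holds the substrate changes by six tenths of a point or more over the second half of the time
- run time (flask): 12 h

- Two extremes bound the flask, with reagent as the limiting reagent. If every reagent stops at the first addition, the charges allow 95.0% of single product. If every substrate taken runs straight through, they allow 31.7% of tris adduct and leave no single product.
- The position between them is set by the half-life count (selectivity factor): the half-lives of single product, 0.47 h each, that pass during one of substrate, 2.2 h. With reagent common to both steps, it cancels, so S = 4.64.
- S is above one but finite, so single product is consumed faster than substrate at equal concentrations, yet not at once, and this flask lies inside both extremes.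
- Let x be the share of the substrate charged not yet taken by reagent. Time then drops out, and single product follows (x − x^S)/(S − 1) of the charge.
- Both half-lives are shorter than the run, so the hand reckoning expects the reagent to be spent.
- A substrate taken holds one to three reagents. Taking two as the middle gives x = 52.5% and single product 13.0%.
- For tris adduct this reckoning gives no figure, just the bound 31.7%.
- Substrate and double product need no reagent. By that step double product has a half-life of 10 h with substrate as charged and 19.6 h with substrate at x, longer than the run, so the hand reckoning calls the flask still moving.
- The forecast says it is still moving, with tris adduct 16.7% and single product 12.6%, the side reaction “moving substrate by about 3 points over the second half”.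
- The simulation gives it is still moving, tris adduct 16.8% and single product 13.0%, so the forecast held.
- At 12.0 h this flask holds 49.4% substrate, and side product took a further 5.01% of free substrate. So x was 54.4%, and S gives 13.3% against the 13.0% found.
- A neighbour flask charged with 0.47 M of reagent ends with 81.4% substrate and 3.68% side product, so x is 83.2%. The same S gives 11.1% of single product, and that neighbour flask holds 11.1%.

The numbers are invented; the result is computed.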